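**Plan**
1. Retrosynthesis: the two phenols are masked as silyl ethers and the C4 ketone is taken back to a 4-methoxyflavan. Ring C is then cut at O1–C2 and C3–C4 in a single operation.
2. Enabling feature: O1–C8a–C4a–C4 of ring C is the O=C–C=C unit of an o-quinone methide of ring A. C2–C3 is the vinyl group of an electron-rich 4-methoxystyrene that carries ring B.
3. Forward: rings A and B come from aromatic starting materials. Ring A receives formyl, two silyl groups, iodine and prenyl; ring B receives prenyl and vinyl. Ring C is formed last from aldehyde, orthoformate and styrene.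
4. Stereochemistry: C2 (S), the only stereocentre of the target, is set by a confined chiral Brønsted acid in the cycloaddition. C4 is transient and is erased by oxidation.
5. End game: OMe→OH exchange at C4, oxidation and buffered desilylation, all non-basic so that C2 is kept.

Key step: step 7

Abbreviations: TBS = tert-butyldimethylsilyl, prenyl = 3-methylbut-2-enyl. Flavonoid numbering is used from 14 on, benzaldehyde numbering for 3–7.
Assumption: the sense of induction of the confined acid cannot be derived for this substrate pair, so the catalyst enantiomer is taken to be the one that delivers the 2S product.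

Step 1
Reactants: 1 2-methylphloroglucinol
Product: 3 2,4,6-trihydroxy-3-methylbenzaldehyde, via aryl iminium chloride 2 (not isolated)
Conditions: POCl3, DMF, EtOAc, 0 °C → rt; then H2O, 60 °C
Reagents that add atoms: N,N-dimethylformamide, CN(C)C=O; water, O
Why: Vilsmeier–Haack formylation, in which the two open ring positions of 1 are equivalent and very electron-rich, the first iminium group deactivates the ring against a second attack, and aqueous hydrolysis of 2 releases the aldehyde.

Step 2
Reactants: 3 2,4,6-trihydroxy-3-methylbenzaldehyde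
Product: 4 2-hydroxy-3-methyl-4,6-bis(TBSO)benzaldehyde
Conditions: TBSCl (2.1 equiv), imidazole, DMF, 0 °C
Reagents that add atoms: tert-butyldimethylsilyl chloride, CC(C)(C)[Si](C)(C)Cl
Why: Regioselective silyl ether formation, in which the unchelated 4-OH reacts first, the chelated OH beside C5–H is far more accessible to the bulky chloride than the one wedged between CHO and CH3, and the last OH is then held in a strong hydrogen bond to the carbonyl group and stays free.

Step 3
Reactants: 4 2-hydroxy-3-methyl-4,6-bis(TBSO)benzaldehyde
Product: 5 2-hydroxy-5-iodo-3-methyl-4,6-bis(TBSO)benzaldehyde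
Conditions: NIS (1.05 equiv), MeCN, 0 °C, dark
Reagents that add atoms: N-iodosuccinimide, O=C1CCC(=O)N1I
Why: Electrophilic aromatic iodination at the only unsubstituted ring carbon, which is para to the free phenol and ortho to both silyloxy groups, carried out before any prenyl group is present because NIS would attack such an alkene.

Step 4
Reactants: 5 2-hydroxy-5-iodo-3-methyl-4,6-bis(TBSO)benzaldehyde; 6 tributyl(prenyl)stannane
Product: 7 2-hydroxy-3-methyl-5-prenyl-4,6-bis(TBSO)benzaldehyde
Conditions: 6 (1.5 equiv), Pd2(dba)3 (5 mol %), AsPh3 (20 mol %), CuI (10 mol %), DMF, 60 °C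
Reagents that add atoms: tributyl(3-methylbut-2-enyl)stannane 6, CCCC[Sn](CCCC)(CCCC)CC=C(C)C
Why: Migita–Kosugi–Stille coupling under neutral, base- and fluoride-free conditions that leave the aldehyde, the free phenol and the aryl silyl ethers alone, with reductive elimination at the unsubstituted terminus of the prenyl–palladium unit giving the linear prenyl arene.

Step 5
Reactants: 8 3-bromo-4-methoxybenzaldehyde; 6 tributyl(prenyl)stannane
Product: 9 4-methoxy-3-prenylbenzaldehyde
Conditions: 6 (1.2 equiv), Pd(PPh3)4 (5 mol %), DMF, 100 °C
Reagents that add atoms: tributyl(3-methylbut-2-enyl)stannane 6, CCCC[Sn](CCCC)(CCCC)CC=C(C)C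
Why: Migita–Kosugi–Stille coupling of an aryl bromide, which tolerates the aldehyde and should again deliver the linear prenyl group through bond formation at the less substituted allyl terminus.

Step 6
Reactants: 9 4-methoxy-3-prenylbenzaldehyde
Product: 10 4-methoxy-3-prenylstyrene
Conditions: Ph3PCH3Br, KOtBu, THF, 0 °C → rt
Reagents that add atoms: methyltriphenylphosphonium bromide, C[P+](c1ccccc1)(c1ccccc1)c1ccccc1.[Br-]
Why: Wittig methylenation with the non-stabilised ylide, which is fast on an aromatic aldehyde and touches neither the trisubstituted alkene nor the aryl methyl ether.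

Step 7
Reactants: 7 2-hydroxy-3-methyl-5-prenyl-4,6-bis(TBSO)benzaldehyde; 10 4-methoxy-3-prenylstyrene; 11 trimethyl orthoformate
Product: 14 (2S,4S)-cis-4-methoxy-2-(4-methoxy-3-prenylphenyl)-8-methyl-6-prenyl-5,7-bis(TBSO)chroman, via dimethyl acetal 12 (not isolated), via methoxy o-quinone methide 13 (not isolated)
Conditions: imidodiphosphorimidate (IDPi, N-triflyl, 3,3'-diaryl-BINOL backbone, 5 mol %, using the enantiomer that gives 2S), 11 (1.5 equiv), 5 Å MS, CH2Cl2, 0 °C; then −70 °C, 10 (1.5 equiv, slow addition); Et3N quench at −70 °C
Reagents that add atoms: trimethyl orthoformate 11, COC(OC)OC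
Why: Proposed new method: the acid turns 7 and 11 into acetal 12, ionises it to the aryl oxocarbenium ion and, through loss of the only phenolic proton, to the 4-methoxy o-quinone methide 13, which stays hydrogen-bonded to the catalyst; the CH2 terminus of styrene 10 then bonds to C4 while O1 closes on the developing p-methoxybenzylic C2 in an asynchronous, inverse-demand oxa-[4+2] cycloaddition. The closest known reaction types are the achiral acid-promoted three-component assembly of 4-alkoxy-2-arylchromans from salicylaldehydes, orthoformates and styrenes, the confined imidodiphosphoric acid catalysed intramolecular [4+2] of alkoxy o-quinone methides formed from salicylaldehydes and unsaturated alcohols, and chiral phosphoric acid catalysed cycloadditions of o-quinone methides with styrenes that carry a binding group; the intermolecular enantioselective version with a styrene lacking such a group has not been shown. Ring C, the only ring formed, closes as a six-membered dihydropyran by the cycloaddition itself, C3–C4 leading and O1–C2 following within one ion-paired event. C2 is controlled by the catalyst, whose pocket exposes one face of the styrene to the bound O1/C4 edge of the heterodiene, and C4 by the endo approach of the aryl group to the E-configured 13, which places aryl and methoxy cis; C4 is erased in step 9, but any trans isomer is removed by chromatography here unless it is shown to share the 2S configuration. Regiochemistry follows from polarity (nucleophilic CH2 to electrophilic C4, O1 to the cation-stabilising carbon), the orientation of ring C from the fact that only the phenol between CHO and CH3 is free, and chemoselectivity from the much higher nucleophilicity of the p-methoxystyrene double bond over the two trisubstituted prenyl alkenes, whose neighbouring phenols on ring A are capped so that no acid-induced chroman closure can occur. Low temperature, slow addition of 10 and the amine quench before warming keep C4 and C2 from re-ionising and hold back cationic oligomerisation of the styrene.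

Step 8
Reactants: 14 (2S,4S)-cis-4-methoxy-2-(4-methoxy-3-prenylphenyl)-8-methyl-6-prenyl-5,7-bis(TBSO)chroman
Product: 15 (2S,4RS)-2-(4-methoxy-3-prenylphenyl)-8-methyl-6-prenyl-5,7-bis(TBSO)chroman-4-ol
Conditions: PPTS (10 mol %), THF/H2O 4:1, 0 °C → rt
Reagents that add atoms: water, O
Why: Acid-catalysed SN1 solvolysis of a benzylic ether, in which C4–OMe ionises easily because the cation is stabilised by O1 and the 5- and 7-silyloxy groups, the large excess of water captures it, and at this mild acidity neither the aryl silyl ethers nor the O1–C2 bond should break, so that C2 stays S while C4 becomes an inconsequential epimer mixture.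

Step 9
Reactants: 15 (2S,4RS)-2-(4-methoxy-3-prenylphenyl)-8-methyl-6-prenyl-5,7-bis(TBSO)chroman-4-ol
Product: 16 (2S)-2-(4-methoxy-3-prenylphenyl)-8-methyl-6-prenyl-5,7-bis(TBSO)chroman-4-one
Conditions: Dess–Martin periodinane, NaHCO3, CH2Cl2, 0 °C → rt
Reagents that add atoms: none
Why: Dess–Martin oxidation of a secondary benzylic alcohol under buffered, non-basic conditions, which merges both C4 epimers into one ketone, spares the two alkenes and the silyl ethers and offers no path for retro-oxa-Michael opening at C2.

Step 10
Reactants: 16 (2S)-2-(4-methoxy-3-prenylphenyl)-8-methyl-6-prenyl-5,7-bis(TBSO)chroman-4-one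
Product: 17 (2S)-5,7-dihydroxy-2-(4-methoxy-3-prenylphenyl)-8-methyl-6-prenylchroman-4-one (CNP0157343.1)
Conditions: TBAF (2.2 equiv), AcOH (2.6 equiv), THF, 0 °C
Reagents that add atoms: none
Why: Fluoride cleavage of aryl silyl ethers, which is fast at low temperature, with acetic acid protonating each phenoxide as it forms so that the E1cB ring opening to the chalcone, the path by which flavanones racemise, is suppressed.

**Compound list**
1 | 2-methylphloroglucinol (2-methylbenzene-1,3,5-triol) | Cc1c(O)cc(O)cc1O | starting material
2 | dimethyl(2,4,6-trihydroxy-3-methylbenzylidene)iminium chloride, not isolated | C[N+](C)=Cc1c(O)c(C)c(O)cc1O.[Cl-] | intermediate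
3 | 2,4,6-trihydroxy-3-methylbenzaldehyde | O=Cc1c(O)c(C)c(O)cc1O | intermediate
4 | 2-hydroxy-3-methyl-4,6-bis(tert-butyldimethylsilyloxy)benzaldehyde | O=Cc1c(O)c(C)c(O[Si](C)(C)C(C)(C)C)cc1O[Si](C)(C)C(C)(C)C | intermediate
5 | 2-hydroxy-5-iodo-3-methyl-4,6-bis(tert-butyldimethylsilyloxy)benzaldehyde | O=Cc1c(O)c(C)c(O[Si](C)(C)C(C)(C)C)c(I)c1O[Si](C)(C)C(C)(C)C | intermediate
6 | tributyl(3-methylbut-2-enyl)stannane | CCCC[Sn](CCCC)(CCCC)CC=C(C)C | starting material
7 | 2-hydroxy-3-methyl-5-(3-methylbut-2-enyl)-4,6-bis(tert-butyldimethylsilyloxy)benzaldehyde | O=Cc1c(O)c(C)c(O[Si](C)(C)C(C)(C)C)c(CC=C(C)C)c1O[Si](C)(C)C(C)(C)C | intermediate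
8 | 3-bromo-4-methoxybenzaldehyde | COc1ccc(C=O)cc1Br | starting material
9 | 4-methoxy-3-(3-methylbut-2-enyl)benzaldehyde | COc1ccc(C=O)cc1CC=C(C)C | intermediate
10 | 4-methoxy-3-(3-methylbut-2-enyl)styrene | C=Cc1ccc(OC)c(CC=C(C)C)c1 | intermediate
11 | trimethyl orthoformate | COC(OC)OC | starting material
12 | dimethyl acetal of 7, not isolated | COC(OC)c1c(O)c(C)c(O[Si](C)(C)C(C)(C)C)c(CC=C(C)C)c1O[Si](C)(C)C(C)(C)C | intermediate
13 | (6E)-6-(methoxymethylidene)-2-methyl-4-(3-methylbut-2-enyl)-3,5-bis(tert-butyldimethylsilyloxy)cyclohexa-2,4-dien-1-one, not isolated | CO/C=C1/C(=O)C(C)=C(O[Si](C)(C)C(C)(C)C)C(CC=C(C)C)=C1O[Si](C)(C)C(C)(C)C | intermediate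
14 | (2S,4S)-4-methoxy-2-[4-methoxy-3-(3-methylbut-2-enyl)phenyl]-8-methyl-6-(3-methylbut-2-enyl)-5,7-bis(tert-butyldimethylsilyloxy)chroman (2,4-cis) | COc1ccc([C@@H]2C[C@H](OC)c3c(O[Si](C)(C)C(C)(C)C)c(CC=C(C)C)c(O[Si](C)(C)C(C)(C)C)c(C)c3O2)cc1CC=C(C)C | intermediate
15 | (2S,4RS)-2-[4-methoxy-3-(3-methylbut-2-enyl)phenyl]-8-methyl-6-(3-methylbut-2-enyl)-5,7-bis(tert-butyldimethylsilyloxy)chroman-4-ol (C4 epimer mixture, C4 left undefined) | COc1ccc([C@@H]2CC(O)c3c(O[Si](C)(C)C(C)(C)C)c(CC=C(C)C)c(O[Si](C)(C)C(C)(C)C)c(C)c3O2)cc1CC=C(C)C | intermediate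
16 | (2S)-2-[4-methoxy-3-(3-methylbut-2-enyl)phenyl]-8-methyl-6-(3-methylbut-2-enyl)-5,7-bis(tert-butyldimethylsilyloxy)chroman-4-one | COc1ccc([C@@H]2CC(=O)c3c(O[Si](C)(C)C(C)(C)C)c(CC=C(C)C)c(O[Si](C)(C)C(C)(C)C)c(C)c3O2)cc1CC=C(C)C | intermediate
17 | (2S)-5,7-dihydroxy-2-[4-methoxy-3-(3-methylbut-2-enyl)phenyl]-8-methyl-6-(3-methylbut-2-enyl)chroman-4-one | COc1ccc([C@@H]2CC(=O)c3c(O)c(CC=C(C)C)c(O)c(C)c3O2)cc1CC=C(C)C | target

**Total step count:** 10. **Longest linear sequence:** 8 (steps 1–4 and 7–10); steps 5 and 6 form the second branch.

**Steps most likely to fail**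

Step 7.
- **Risk:** The catalyst may discriminate poorly between the styrene faces, because the hexasubstituted heterodiene is large. A stepwise cationic course could turn an imperfect cis/trans ratio into loss of purity at C2. The acid may also start oligomerisation or hydromethoxylation of the styrene, and the product may re-ionise on warming.
- **Fallback (from 7, 10 and 11, back at 16):** The three components are combined under an achiral acid (Sc(OTf)3 or TfOH cat., CH2Cl2, −20 °C). This is the known racemic form of the reaction and gives the racemic cis-4-methoxyflavan F1. Solvolysis and Dess–Martin oxidation as in steps 8 and 9 lead through the racemic flavan-4-ol F2 to the racemic bis-silyl flavanone F3. A kinetic resolution by Noyori-type asymmetric transfer hydrogenation (Cp*Rh–TsDPEN, HCO2H/Et3N, EtOAc, rt) follows; this is a known way to split racemic flavanones. It reduces the 2R ketone to the (2R,4R)-cis-flavan-4-ol F4, which is removed by chromatography. The unreacted 2S ketone is 16. The stereochemistry then comes from the resolution and no longer from the ring-forming step.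

Step 4.
- **Risk:** Oxidative addition and transmetalation may be slow at an iodide flanked by two out-of-plane silyloxy groups. Protodeiodination or prenyl transfer to the aldehyde could then take over.
- **Fallback (from 4, bypassing 5, back at 7):** The free phenol of 4 is O-prenylated under Mitsunobu conditions (3-methylbut-2-en-1-ol, PPh3, DIAD, THF, 0 °C) to the prenyl aryl ether F5. This ether is heated (Eu(fod)3 cat., PhCl, 90 °C, or N,N-diethylaniline, 190 °C). Both ortho positions are blocked, so a Claisen shift to the methyl-bearing ortho carbon is followed by a Cope shift to the para carbon and tautomerisation. This places a linear prenyl group at C5 and frees the same phenol again, which is 7.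

Step 8.
- **Risk:** Loss of a proton from C3 of the C4 cation may compete with capture by water. The resulting elimination opens a path to erosion at C2. Prolonged acid contact may also strip silyl groups.
- **Fallback (from 14, back at 16, no new compound, F0):** C4 is oxidised without ever breaking the C4–O bond by ionisation. DDQ in CH2Cl2/pH 7 buffer at 0 °C abstracts hydride from the C4–H bond of the electron-rich benzylic methyl ether. Water then adds to the oxocarbenium ion and methanol leaves, which gives ketone 16 directly and omits 15.

**Further compounds**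
F1 | step 7 | racemic cis-4-methoxy-2-(4-methoxy-3-prenylphenyl)-8-methyl-6-prenyl-5,7-bis(TBSO)chroman | COc1ccc(C2CC(OC)c3c(O[Si](C)(C)C(C)(C)C)c(CC=C(C)C)c(O[Si](C)(C)C(C)(C)C)c(C)c3O2)cc1CC=C(C)C
F2 | step 7 | racemic 2-(4-methoxy-3-prenylphenyl)-8-methyl-6-prenyl-5,7-bis(TBSO)chroman-4-ol | COc1ccc(C2CC(O)c3c(O[Si](C)(C)C(C)(C)C)c(CC=C(C)C)c(O[Si](C)(C)C(C)(C)C)c(C)c3O2)cc1CC=C(C)C
F3 | step 7 | racemic 2-(4-methoxy-3-prenylphenyl)-8-methyl-6-prenyl-5,7-bis(TBSO)chroman-4-one | COc1ccc(C2CC(=O)c3c(O[Si](C)(C)C(C)(C)C)c(CC=C(C)C)c(O[Si](C)(C)C(C)(C)C)c(C)c3O2)cc1CC=C(C)C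
F4 | step 7 | (2R,4R)-cis-2-(4-methoxy-3-prenylphenyl)-8-methyl-6-prenyl-5,7-bis(TBSO)chroman-4-ol | COc1ccc([C@H]2C[C@@H](O)c3c(O[Si](C)(C)C(C)(C)C)c(CC=C(C)C)c(O[Si](C)(C)C(C)(C)C)c(C)c3O2)cc1CC=C(C)C
F5 | step 4 | 3-methyl-2-(3-methylbut-2-enyloxy)-4,6-bis(TBSO)benzaldehyde | O=Cc1c(OCC=C(C)C)c(C)c(O[Si](C)(C)C(C)(C)C)cc1O[Si](C)(C)C(C)(C)C
F0 | step 8 | none | none
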